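**Retrosynthetic overview**

1. Target 26 ⇐ Heck coupling of the (E)-alkenyl iodide 24 with 2-methylbut-3-en-2-ol (25); the cis-epoxy acetate ⇐ hydroxyl-directed epoxidation and acetylation of the 1β-allylic alcohol 22 (oxirane ring formed last).
2. 22 ⇐ alkyne 20 (carboalumination/iodination) ⇐ exocyclic methylene of 14 (hydroboration, oxidation, equilibration at C7, homologation); C1–O ⇐ oxidative 1,3-transposition of the tertiary allylic alcohol 11, reduction, Mitsunobu inversion; C8=C9 is reduced to CH2–CH2 by diimide.
3. Key disconnection: both carbocycles of 11 in one operation, C8=C9 (five-membered ring, closed first) and C1=C2 (seven-membered ring, closed second), by ring-opening/double ring-closing metathesis of the monocyclic cyclopropene 10.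
4. Enabling feature: the 3-methyl-3-alkylcyclopropene ring of 10. Its quaternary sp3 carbon becomes C10 and its two equivalent, strained olefinic CH groups become C9 and C1; C6 next to it carries a buta-1,3-dien-2-yl group (C7, C8, C11) and a vinyl carbinol chain (C5 to C2).
5. 10 ⇐ (S)-limonene (1): cleavage of the ring alkene gives C6 with both arms, and the isopropenyl group is turned into the cyclopropene (CBr2 addition, mono-reduction, dehydrobromination).

Key step: step 9

Remark on locants: seven-membered ring C1 (acetoxy carbon), C2, C3 (oxirane carbons, C3 bears the methyl), C4, C5, C6 (ring-fusion CH); five-membered ring C6, C7 (side-chain carbon), C8, C9, C10 (quaternary ring-fusion carbon); C11 is the first side-chain carbon; β is the face of H-6, α the face of the C10 methyl.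

Remark on mixtures: centres that are erased later (oxirane carbons of 2–4, the cyclopropane centres of 3–9, C7 of 6, the carbinol carbon C3 of 9–11) are carried as diastereomer mixtures and are left unspecified in the SMILES.

Step 1
Reactants: 1 (S)-(−)-limonene
Product: 2 (4S)-limonene 1,2-oxide (cis/trans mixture)
Conditions: mCPBA (1.0 equiv), NaHCO3, CH2Cl2, 0 °C
Reagents that add atoms: mCPBA, O=C(OO)c1cccc(Cl)c1
Why: Prilezhaev epoxidation is much faster at the electron-rich trisubstituted ring alkene than at the isopropenyl group, and the cis/trans mixture is of no consequence because both oxirane carbons are cleaved in step 4.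

Step 2
Reactants: 2 (4S)-limonene 1,2-oxide
Product: 3 (4S)-4-(2,2-dibromo-1-methylcyclopropyl)-1-methyl-7-oxabicyclo[4.1.0]heptane (diastereomer mixture)
Conditions: CHBr3, 50% aq. NaOH, BnEt3NCl (cat.), CH2Cl2, rt
Reagents that add atoms: bromoform, BrC(Br)Br
Why: Phase-transfer dibromocarbene cyclopropanation should take place at the only remaining alkene while the base-stable trisubstituted oxirane survives, and the new cyclopropane centres are erased in step 8.

Step 3
Reactants: 3 dibromocyclopropane
Product: 4 (4S)-4-(2-bromo-1-methylcyclopropyl)-1-methyl-7-oxabicyclo[4.1.0]heptane (diastereomer mixture)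
Conditions: Bu3SnH (1.05 equiv), AIBN (cat.), benzene, 50 °C
Reagents that add atoms: none
Why: Radical mono-debromination of a gem-dibromocyclopropane with one equivalent of tin hydride should stop at the monobromide because the second C–Br bond is reduced far more slowly.

Step 4
Reactants: 4 bromocyclopropyl oxirane
Product: 5 (3S)-3-(2-bromo-1-methylcyclopropyl)-6-oxoheptanal
Conditions: H5IO6, THF/H2O, 0 °C to rt
Reagents that add atoms: periodic acid, O=I(O)(O)(O)(O)O
Why: Periodic acid hydrolyses the oxirane and cleaves the glycol in one pot (Malaprade cleavage), so both oxirane diastereomers should converge on the same keto aldehyde with C6 untouched.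

Step 5
Reactants: 5 keto aldehyde
Product: 7 (3S)-3-(2-bromo-1-methylcyclopropyl)-2-methylene-6-oxoheptanal, via Mannich base 6 (not isolated)
Conditions: Me2N=CH2 I (Eschenmoser's salt), NEt3, CH2Cl2, rt
Reagents that add atoms: Eschenmoser's salt, C=[N+](C)C.[I-]
Why: Mannich reaction at the more readily enolised aldehyde α-CH2 followed by β-elimination of dimethylamine should give the α-methylene aldehyde without touching the methyl ketone.

Step 6
Reactants: 7 α-methylene aldehyde
Product: 8 (5S)-5-(2-bromo-1-methylcyclopropyl)-6-methyleneoct-7-en-2-one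
Conditions: Ph3PCH3Br, KN(SiMe3)2, THF, −78 °C; then 7 (1.0 equiv ylide), −78 to 0 °C
Reagents that add atoms: methyltriphenylphosphonium bromide, C[P+](c1ccccc1)(c1ccccc1)c1ccccc1.[Br-]
Why: Wittig methylenation with one equivalent of ylide at low temperature is selective for the aldehyde over the methyl ketone and should give the 2-substituted buta-1,3-diene.

Step 7
Reactants: 8 dienyl methyl ketone
Product: 9 (6S)-6-(2-bromo-1-methylcyclopropyl)-3-methyl-7-methylenenona-1,8-dien-3-ol (C3 epimers)
Conditions: CH2=CHMgBr, THF, −78 to 0 °C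
Reagents that add atoms: vinylmagnesium bromide, C=C[Mg]Br
Why: Grignard 1,2-addition to the methyl ketone installs C2 and the C3 methyl carbinol, and the uncontrolled carbinol centre is removed again in step 10.

Step 8
Reactants: 9 bromocyclopropyl trienol
Product: 10 (6S)-3-methyl-6-(1-methylcycloprop-2-en-1-yl)-7-methylenenona-1,8-dien-3-ol (C3 epimers)
Conditions: KOtBu (2.5 equiv), DMSO, rt
Reagents that add atoms: none
Why: 1,2-Dehydrobromination of the bromocyclopropane can only run towards the ring CH2 because the other neighbour is quaternary, which should give the 3,3-disubstituted cyclopropene and erase the cyclopropane stereocentres.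

Step 9
Reactants: 10 cyclopropenyl trienol
Product: 11 trans-fused 3,10-dimethyl-7-methylenebicyclo[5.3.0]deca-1,8-dien-3-ol (H-6 β, 10-CH3 α; C3 epimers)
Conditions: RuCl2(=CHPh)(PCy3)(H2IMes) (second-generation Grubbs catalyst, 10 mol %), 1,4-benzoquinone (20 mol %), toluene, 0.002 M, slow addition of 10, 60 °C
Reagents that add atoms: none
Why: A ruthenium alkylidene loaded on the butadienyl terminus (C8) or on the vinyl carbinol (C2) adds across the highly strained cyclopropene C=C, the metallacyclobutane opens to a cycloalkene and a new alkylidene on the other former cyclopropene carbon, and this alkylidene closes the second ring on the remaining vinyl group with loss of ethylene; opening of the cyclopropene by Ru=CH2 first leads to the same two closures. The closest known reaction type is the ring-rearrangement metathesis (ring opening/ring closing) of 3,3-disubstituted cyclopropenes that carry alkenyl tethers, run here as a double closure. The five-membered ring closes by alkene metathesis between C8 and one cyclopropene CH (C9), which forms the C8=C9 bond, and the seven-membered ring closes by metathesis between the other cyclopropene CH (C1) and C2. The only new stereocentre, C10, is set by C6: in the metallacyclobutane that closes the cyclopentene the bulky ruthenium centre should lie beside H-6 while the C5 chain turns to the exo side, so that the arm left for the seven-membered ring is trans to the C5 chain and the ring fusion is trans. The step needs the 5/7 pairing and this arm selection: the two arms on C10 are the same one-carbon unit, so either order of events gives the 5/7 skeleton, the 1,1-disubstituted C7=CH2 could only close a four-membered ring, and strain release should make the cyclopropene react before a direct C2/C8 closure. High dilution and benzoquinone are used against oligomerisation of the cyclopropene and against alkene migration.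

Step 10
Reactants: 11 bicyclic tertiary allylic alcohol
Product: 12 trans-fused 3,10-dimethyl-7-methylenebicyclo[5.3.0]deca-2,8-dien-1-one
Conditions: [C5H5NH][CrO3Cl] (pyridinium chlorochromate), 4 Å MS, CH2Cl2, rt
Reagents that add atoms: pyridinium chlorochromate, [O-][Cr](=O)(=O)Cl.c1cc[nH+]cc1
Why: Babler–Dauben oxidative 1,3-transposition ([3,3] shift of the chromate ester, then oxidation) should convert both C3 epimers into the same enone with oxygen on C1 and the C2=C3 alkene in place.

Step 11
Reactants: 12 enone
Product: 13 trans-fused 3,10-dimethyl-7-methylenebicyclo[5.3.0]deca-2,8-dien-1α-ol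
Conditions: NaBH4, CeCl3·7H2O, MeOH, −40 °C
Reagents that add atoms: none
Why: Luche 1,2-reduction should deliver hydride to the β face of the carbonyl, anti to the pseudo-axial C10 methyl, giving the 1α-alcohol (hydroxyl cis to that methyl).

Step 12
Reactants: 13 1α-allylic alcohol
Product: 14 trans-fused 3,10-dimethyl-7-methylenebicyclo[5.3.0]deca-2,8-dien-1β-yl 4-nitrobenzoate
Conditions: 4-nitrobenzoic acid, PPh3, DIAD, toluene, 0 °C to rt
Reagents that add atoms: 4-nitrobenzoic acid, O=C(O)c1ccc(cc1)[N+](=O)[O-]
Why: Mitsunobu esterification inverts C1 by SN2 attack of the carboxylate from the open β face, which sets the C1 configuration of the target and protects the oxygen.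

Step 13
Reactants: 14 dienyl 4-nitrobenzoate
Product: 16 trans-fused 7α-(hydroxymethyl)-3,10-dimethylbicyclo[5.3.0]deca-2,8-dien-1β-yl 4-nitrobenzoate, via B-alkyl-9-BBN adduct 15 (not isolated)
Conditions: 9-BBN, THF, 0 °C to rt; then 30% H2O2, pH 7 phosphate buffer
Reagents that add atoms: hydrogen peroxide, OO
Why: Anti-Markovnikov hydroboration with 9-BBN is selective for the terminal exocyclic methylene over the hindered di- and trisubstituted ring alkenes, hydrogen should add to C7 from the less hindered β face, and this C7 centre is corrected in step 16.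

Step 14
Reactants: 16 homoallylic alcohol
Product: 17 trans-fused 7α-(hydroxymethyl)-3,10-dimethylbicyclo[5.3.0]dec-2-en-1β-yl 4-nitrobenzoate
Conditions: 2-nitrobenzenesulfonylhydrazide (NBSH), NEt3, CH2Cl2, rt
Reagents that add atoms: none
Why: Diimide reduction (concerted syn transfer of H2) should saturate the cis-disubstituted cyclopentene C8=C9 to the CH2–CH2 unit of the target while leaving the trisubstituted allylic alkene, the ester and the nitro group untouched.

Step 15
Reactants: 17 primary alcohol
Product: 18 trans-fused 7α-formyl-3,10-dimethylbicyclo[5.3.0]dec-2-en-1β-yl 4-nitrobenzoate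
Conditions: Dess–Martin periodinane, CH2Cl2, rt
Reagents that add atoms: none
Why: Dess–Martin oxidation converts the primary alcohol into the aldehyde under neutral conditions that do not touch the allylic ester.

Step 16
Reactants: 18 aldehyde ester
Product: 20 trans-fused 7β-ethynyl-3,10-dimethylbicyclo[5.3.0]dec-2-en-1β-ol, via 7β-formyl-1β-ol 19 (not isolated)
Conditions: K2CO3, MeOH, rt; then dimethyl (1-diazo-2-oxopropyl)phosphonate, rt
Reagents that add atoms: dimethyl (1-diazo-2-oxopropyl)phosphonate, CC(=O)C(=[N+]=[N-])P(=O)(OC)OC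
Why: Methanolic carbonate cleaves the activated ester and equilibrates the α-branched aldehyde to the more stable 7β epimer (trans to the C5 ring bond and anti to the C10 methyl), and the Ohira–Bestmann variant of the Seyferth–Gilbert homologation then turns it into the terminal alkyne.

Step 17
Reactants: 20 alkynol
Product: 22 trans-fused 7β-[(E)-1-iodoprop-1-en-2-yl]-3,10-dimethylbicyclo[5.3.0]dec-2-en-1β-ol, via alkenylalane 21 (not isolated)
Conditions: AlMe3 (4 equiv), Cp2ZrCl2 (0.5 equiv), CH2Cl2, 0 °C to rt; then I2, THF, −30 °C; aq. Na2S2O3/NaHCO3 work-up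
Reagents that add atoms: trimethylaluminium, C[Al](C)C; iodine, II
Why: Negishi zirconium-catalysed carboalumination adds methyl and aluminium syn across the terminal alkyne with methyl on the internal carbon, and iodinolysis with retention should give the (E)-2-methylalkenyl iodide while the hydroxyl is carried as its aluminium alkoxide.

Step 18
Reactants: 22 allylic alcohol
Product: 23 trans-fused 2β,3β-epoxy-7β-[(E)-1-iodoprop-1-en-2-yl]-3,10-dimethylbicyclo[5.3.0]decan-1β-ol
Conditions: VO(acac)2 (5 mol %), tBuOOH, CH2Cl2, 0 °C to rt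
Reagents that add atoms: tert-butyl hydroperoxide, CC(C)(C)OO
Why: Vanadium-catalysed hydroxyl-directed epoxidation delivers oxygen to the C2=C3 face syn to the 1β-hydroxyl, which sets C2 and C3 as the cis-epoxy alcohol and leaves the alkenyl iodide alone.

Step 19
Reactants: 23 epoxy alcohol
Product: 24 trans-fused 2β,3β-epoxy-7β-[(E)-1-iodoprop-1-en-2-yl]-3,10-dimethylbicyclo[5.3.0]decan-1β-yl acetate
Conditions: Ac2O, pyridine, DMAP (cat.), CH2Cl2, rt
Reagents that add atoms: acetic anhydride, CC(=O)OC(C)=O
Why: DMAP-catalysed acylation should acetylate the hindered secondary alcohol without opening the oxirane.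

Step 20
Reactants: 24 alkenyl iodide; 25 2-methylbut-3-en-2-ol
Product: 26 CNP0265175.2 (1β-acetoxy-2β,3β-epoxy-7β-[(2E,4E)-6-hydroxy-6-methylhepta-2,4-dien-2-yl]-3,10-dimethyl-trans-bicyclo[5.3.0]decane)
Conditions: Pd(OAc)2 (10 mol %), AgOAc (1.5 equiv), 25 (3 equiv), DMF, rt to 50 °C
Reagents that add atoms: 2-methylbut-3-en-2-ol, CC(C)(O)C=C
Why: Mizoroki–Heck coupling under silver-promoted neutral conditions adds the alkenylpalladium to the terminal carbon of 25, and β-hydride elimination, possible only away from the carbinol, should give the (E,E)-diene with the iodide geometry retained and the acetate and oxirane intact.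

**Compound list**

1 | (S)-(−)-limonene | CC1=CC[C@H](CC1)C(C)=C | starting material
2 | (4S)-limonene 1,2-oxide (cis/trans mixture) | CC12OC1C[C@H](CC2)C(C)=C | intermediate
3 | (4S)-4-(2,2-dibromo-1-methylcyclopropyl)-1-methyl-7-oxabicyclo[4.1.0]heptane | CC12OC1C[C@H](CC2)C1(C)CC1(Br)Br | intermediate
4 | (4S)-4-(2-bromo-1-methylcyclopropyl)-1-methyl-7-oxabicyclo[4.1.0]heptane | CC12OC1C[C@H](CC2)C1(C)CC1Br | intermediate
5 | (3S)-3-(2-bromo-1-methylcyclopropyl)-6-oxoheptanal | CC(=O)CC[C@@H](CC=O)C1(C)CC1Br | intermediate
6 | Mannich base, (3S)-3-(2-bromo-1-methylcyclopropyl)-2-[(dimethylamino)methyl]-6-oxoheptanal | CC(=O)CC[C@@H](C(CN(C)C)C=O)C1(C)CC1Br | intermediate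
7 | (3S)-3-(2-bromo-1-methylcyclopropyl)-2-methylene-6-oxoheptanal | CC(=O)CC[C@@H](C(=C)C=O)C1(C)CC1Br | intermediate
8 | (5S)-5-(2-bromo-1-methylcyclopropyl)-6-methyleneoct-7-en-2-one | CC(=O)CC[C@@H](C(=C)C=C)C1(C)CC1Br | intermediate
9 | (6S)-6-(2-bromo-1-methylcyclopropyl)-3-methyl-7-methylenenona-1,8-dien-3-ol | CC(O)(C=C)CC[C@@H](C(=C)C=C)C1(C)CC1Br | intermediate
10 | (6S)-3-methyl-6-(1-methylcycloprop-2-en-1-yl)-7-methylenenona-1,8-dien-3-ol | CC(O)(C=C)CC[C@@H](C(=C)C=C)C1(C)C=C1 | intermediate
11 | trans-fused 3,10-dimethyl-7-methylenebicyclo[5.3.0]deca-1,8-dien-3-ol (H-6 β, 10-CH3 α) | C1=CC(C)(O)CC[C@H]2C(=C)C=C[C@]12C | intermediate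
12 | trans-fused 3,10-dimethyl-7-methylenebicyclo[5.3.0]deca-2,8-dien-1-one | O=C1C=C(C)CC[C@H]2C(=C)C=C[C@]12C | intermediate
13 | trans-fused 3,10-dimethyl-7-methylenebicyclo[5.3.0]deca-2,8-dien-1α-ol | O[C@H]1C=C(C)CC[C@H]2C(=C)C=C[C@]12C | intermediate
14 | trans-fused 3,10-dimethyl-7-methylenebicyclo[5.3.0]deca-2,8-dien-1β-yl 4-nitrobenzoate | O=C(O[C@@H]1C=C(C)CC[C@H]2C(=C)C=C[C@]12C)c1ccc(cc1)[N+](=O)[O-] | intermediate
15 | B-alkyl-9-BBN adduct of 14 (boron on C11, H-7 β) | O=C(O[C@@H]1C=C(C)CC[C@H]2[C@@H](CB3C4CCCC3CCC4)C=C[C@]12C)c1ccc(cc1)[N+](=O)[O-] | intermediate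
16 | trans-fused 7α-(hydroxymethyl)-3,10-dimethylbicyclo[5.3.0]deca-2,8-dien-1β-yl 4-nitrobenzoate | O=C(O[C@@H]1C=C(C)CC[C@H]2[C@@H](CO)C=C[C@]12C)c1ccc(cc1)[N+](=O)[O-] | intermediate
17 | trans-fused 7α-(hydroxymethyl)-3,10-dimethylbicyclo[5.3.0]dec-2-en-1β-yl 4-nitrobenzoate | O=C(O[C@@H]1C=C(C)CC[C@H]2[C@@H](CO)CC[C@]12C)c1ccc(cc1)[N+](=O)[O-] | intermediate
18 | trans-fused 7α-formyl-3,10-dimethylbicyclo[5.3.0]dec-2-en-1β-yl 4-nitrobenzoate | O=C(O[C@@H]1C=C(C)CC[C@H]2[C@@H](C=O)CC[C@]12C)c1ccc(cc1)[N+](=O)[O-] | intermediate
19 | trans-fused 7β-formyl-3,10-dimethylbicyclo[5.3.0]dec-2-en-1β-ol | O[C@@H]1C=C(C)CC[C@H]2[C@H](C=O)CC[C@]12C | intermediate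
20 | trans-fused 7β-ethynyl-3,10-dimethylbicyclo[5.3.0]dec-2-en-1β-ol | O[C@@H]1C=C(C)CC[C@H]2[C@H](C#C)CC[C@]12C | intermediate
21 | (E)-alkenyl(dimethyl)alane of 20, hydroxyl as dimethylaluminium alkoxide | C[Al](C)O[C@@H]1C=C(C)CC[C@H]2[C@H](/C(C)=C/[Al](C)C)CC[C@]12C | intermediate
22 | trans-fused 7β-[(E)-1-iodoprop-1-en-2-yl]-3,10-dimethylbicyclo[5.3.0]dec-2-en-1β-ol | O[C@@H]1C=C(C)CC[C@H]2[C@H](/C(C)=C/I)CC[C@]12C | intermediate
23 | trans-fused 2β,3β-epoxy-7β-[(E)-1-iodoprop-1-en-2-yl]-3,10-dimethylbicyclo[5.3.0]decan-1β-ol | O[C@@H]1[C@@H]2O[C@]2(C)CC[C@H]2[C@H](/C(C)=C/I)CC[C@]12C | intermediate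
24 | trans-fused 2β,3β-epoxy-7β-[(E)-1-iodoprop-1-en-2-yl]-3,10-dimethylbicyclo[5.3.0]decan-1β-yl acetate | CC(=O)O[C@@H]1[C@@H]2O[C@]2(C)CC[C@H]2[C@H](/C(C)=C/I)CC[C@]12C | intermediate
25 | 2-methylbut-3-en-2-ol | CC(C)(O)C=C | starting material
26 | CNP0265175.2 | CC(=O)O[C@@H]1[C@@H]2O[C@]2(C)CC[C@H]2[C@H](/C(C)=C/C=C/C(C)(C)O)CC[C@]12C | target

**Step count and risks**

Total step count: 20. Longest linear sequence: 20 steps (1 to 26; 25 is used as purchased).

Steps most likely to fail:

Step 9. What may go wrong is loss of the selection between the two cyclopropene carbons: if the ruthenium methylidene opens the cyclopropene before the catalyst is loaded on a tether, the C6-controlled bicyclic transition state is bypassed. Intermolecular oligomerisation of the cyclopropene is the second risk. The fallback moves the arm selection from the substrate to the reagent. It sets out from 10, which is silylated (TMSCl, imidazole, CH2Cl2) to the trimethylsilyl ether of 10 F1. F1 is submitted to asymmetric ring-opening/ring-closing metathesis with the chiral molybdenum alkylidene Mo(=N-2,6-iPr2C6H3)(=CHCMe2Ph)(3,3'-di-tert-butyl-5,5',6,6'-tetramethylbiphenyl-2,2'-diolate) in benzene, using the enantiomer of the diolate that is matched with C6. This should give the trimethylsilyl ether of 11 F2. Desilylation (K2CO3, MeOH) comes back to the route at 11.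

Step 12. What may go wrong is elimination to a diene or SN2' attack instead of SN2 displacement at the carbinol next to the quaternary carbon; the step also depends on the facial selectivity of step 11. The fallback replaces substrate-controlled reduction plus inversion by reagent-controlled reduction. It sets out from 12, which is reduced with (S)-2-methyl-CBS-oxazaborolidine and catecholborane in toluene at −78 °C; the quaternary C10 side is expected to act as the large group, and the (R)-reagent is the control. This should give trans-fused 3,10-dimethyl-7-methylenebicyclo[5.3.0]deca-2,8-dien-1β-ol F3 directly. Acylation with 4-nitrobenzoyl chloride, pyridine and DMAP comes back to the route at 14.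

Step 8. What may go wrong is base-induced migration of the 2-substituted diene (deprotonation at C6) or addition of the tertiary alkoxide to the new cyclopropene during the dehydrobromination. The fallback unveils the cyclopropene before any diene or carbonyl group is present and carries it through. It sets out from 4, which is dehydrobrominated (KOtBu, DMSO, rt) to (4S)-1-methyl-4-(1-methylcycloprop-2-en-1-yl)-7-oxabicyclo[4.1.0]heptane F4. Cleavage with H5IO6 in buffered THF/H2O at 0 °C gives (3S)-3-(1-methylcycloprop-2-en-1-yl)-6-oxoheptanal F5. Methylenation with Eschenmoser's salt and NEt3 gives (3R)-2-methylene-3-(1-methylcycloprop-2-en-1-yl)-6-oxoheptanal F6. Wittig methylenation gives (5S)-5-(1-methylcycloprop-2-en-1-yl)-6-methyleneoct-7-en-2-one F7. Addition of CH2=CHMgBr comes back to the route at 10.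

Further compounds
F1 | step 9 | trimethylsilyl ether of 10 | C[Si](C)(C)OC(C)(C=C)CC[C@@H](C(=C)C=C)C1(C)C=C1
F2 | step 9 | trimethylsilyl ether of 11 | C1=CC(C)(O[Si](C)(C)C)CC[C@H]2C(=C)C=C[C@]12C
F3 | step 12 | trans-fused 3,10-dimethyl-7-methylenebicyclo[5.3.0]deca-2,8-dien-1β-ol | O[C@@H]1C=C(C)CC[C@H]2C(=C)C=C[C@]12C
F4 | step 8 | (4S)-1-methyl-4-(1-methylcycloprop-2-en-1-yl)-7-oxabicyclo[4.1.0]heptane | CC12OC1C[C@H](CC2)C1(C)C=C1
F5 | step 8 | (3S)-3-(1-methylcycloprop-2-en-1-yl)-6-oxoheptanal | CC(=O)CC[C@@H](CC=O)C1(C)C=C1
F6 | step 8 | (3R)-2-methylene-3-(1-methylcycloprop-2-en-1-yl)-6-oxoheptanal | CC(=O)CC[C@@H](C(=C)C=O)C1(C)C=C1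
F7 | step 8 | (5S)-5-(1-methylcycloprop-2-en-1-yl)-6-methyleneoct-7-en-2-one | CC(=O)CC[C@@H](C(=C)C=C)C1(C)C=C1
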